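The trap in these runs is to read their straight early climb as a law for every vessel.

| flask | starting material | second substrate | enzyme | remark | time |
|---|---|---|---|---|---|
| dusk | 20 mM | 20 mM | 2 µM | run made earlier |  |
| noon | 20 mM | 20 mM | 2.8 µM | run made earlier |  |
| dawn | 20 mM | 20 mM | 4.4 µM | run made earlier |  |
| alder | 20 mM (fed, over 1.00 min) | 20.0 mM | 2.0 µM | all but starting material at the start; starting material goes in evenly over 1.00 min, the run ends at 2.0 min | 2.0 min |
| elm | 20 mM | 20.0 mM | 2.0 µM | a closed flask charged with all of it at once and left for 2.0 min | 2.0 min |
| oak | 20 mM | 20.0 mM (fed, over 1.00 min) | 2.0 µM | all but second substrate at the start; second substrate goes in evenly over 1.00 min, the run ends at 2.0 min | 2.0 min |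
| maple | 20 mM | 20.0 mM | 2.0 µM | one stirred flow tank at steady state, fed with the mixture as stated, mean residence time 2.0 min |  |

dusk run (percent of the starting material charged)

| time / s | target / % |
|---|---|
| 10.0 | 9.5 |
| 20.0 | 15.7 |
| 30.0 | 24.6 |
| 60.0 | 46.7 |
| 120 | 66.6 |

noon run (percent of the starting material charged)

| time / min | target / % |
|---|---|
| 0.500 | 36.5 |
| 1.00 | 62.4 |
| 1.33 | 71.3 |
| 2.00 | 73.0 |
| 2.50 | 72.5 |

dawn run (percent of the starting material charged)

| time / min | target / % |
|---|---|
| 0.200 | 22.8 |
| 0.667 | 69.0 |
| 1.00 | 77.0 |
| 1.50 | 81.0 |
| 2.50 | 79.3 |

(readings scatter by 1 percentage point)

- the stated concentrations are those of everything mixed, before any reaction; amounts are the same in each set-up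
- the feed brings no volume worth counting
- the earlier runs were made in a closed, stirred flask

- the set-up with the highest amount of target at the outlet or at the end, in percent of the starting material put in ("none" if the first two lie within 2 percentage points) (alder / elm / oak / maple / none)
- amount of target at the outlet or at the end, in percent of the starting material put in, alder
- amount of target at the outlet or at the end, in percent of the starting material put in, elm
- amount of target at the outlet or at the end, in percent of the starting material put in, oak
- amount of target at the outlet or at the end, in percent of the starting material put in, maple

The dusk run makes 46.7% of target by 60.0 s. Dusk's clearing time is therefore 2.14 min: the time the enzyme would need, at its early pace, to turn the charge into target. Read the same way, noon gives 1.37 min and dawn 0.877 min, so in these readings more enzyme goes with a shorter time.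

One chemist holds the clock view. The enzyme keeps a fixed pace (zero-order in starting material), so the level in the flask doesn't matter, and dusk's 66.6% at 120 s stands for each set-up.

The other points out that the end values climb with enzyme, from 66.6% in dusk to 73.0% in noon. Something competes with the enzyme, and a loss that feeds on standing starting material must shrink when that level is held down.

The clock holder answers that alder's feed lasts 1.00 min, less than the clearing time, so starting material still piles up in alder, to a peak of 53.3% of the charge.

My own reckoning replaces each curve by its mean. A straight-sided curve's mean goes with its peak, and elm's peak is the charge itself. Taking the loss as proportional to the level, I scale dusk's shortfall by alder's peak, which gives a loss of 17.8%, so my estimate for alder is 82.2% once its starting material has cleared, though the run stops at 2.0 min.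

The forecast takes the second side with a lower figure: “Feeding it then keeps its standing level low”. It prints alder 80%, elm 66%, oak 63%, maple 62%, and names alder best.

The simulation puts alder first: alder 77.0%, elm 67.1%, oak 68.0%, maple 72.1%. Alder stands 9.9 percentage points above elm, against the clock view, while maple stands 10 points above the forecast.

    starting material + enzyme ⇌ complex A (K = 510 L mol⁻¹, k = 65000 L mol⁻¹ s⁻¹)
    complex A → enzyme + target (k = 120 s⁻¹)
    2 starting material → self-condensation product (k = 0.380 L mol⁻¹ s⁻¹)
    complex B → enzyme + second product (k = 2600 s⁻¹)
    second substrate + enzyme ⇌ complex B (K = 100 L mol⁻¹, k = 1.70 × 10⁶ L mol⁻¹ s⁻¹)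

Elm's mixture, stopped at 0.500 min, holds self-condensation product 24.9% beside target 24.9%. Alder at 1.00 min, with starting material at 49.8% against the reckoned peak of 53.3%, holds self-condensation product 10.2% beside target 40.0%. The clock view keeps its ground for target in a neighbour of elm charged with 5.0 × 10⁻⁴ mM of enzyme, where the clearing time scales to 8.57 min, longer than 2.0 min, and the pace gives 23.3%. That neighbour ends with 22.0% of target.

(The data come from a simulation with constants of no real substance; the scatter is artificial.)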